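The data stem from a simulated flask with constants of no real substance, and the scatter is random.

**Charge balance.** Whatever substrate the coupling takes up stays in the flask in some form, so in the spring flask, the one asked about, target is a share of what the smaller charge allows.

| setting | spring | dawn | flask |
|---|---|---|---|
| substrate | 41 mM | 41 mM | 41 mM |
| coupling partner | 45.1 mM | 23 mM | 45.1 mM |
| temperature | 80 °C | 86 °C | 80 °C |
| remark | the very flask that is asked about, followed so far | run made earlier |  |
| time |  |  | 30 min |

- spring (time / min: target / %, substrate / %): 8.00: 52.5, 0; 15.0: 49.0, 0.1; 25.0: 48.8, 0; 30.0: 47.7, 0.4
- dawn (time / min: target / %, substrate / %): 2.50: 28.3, 28.2; 8.00: 27.9, 16.9; 15.0: 26.7, 12.0; 20.0: 27.7, 10.1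

(scatter of a reading: 1 percentage point)

- grey: change nothing and wait 1.0 h more
- blue: at 30 min add coupling partner, 100 % of the amount charged, then wait 1.0 h
- ochre: at 30 min take out 90 % of the target then present, then wait 1.0 h
- green: at 30 min raise the temperature by 10 K, then wait 1.0 h

- target taken out counts as made
- additions bring no volume worth counting

* target, in percent of the substrate first charged, at 30 min
* the remedy with the largest gain of target, or "none" below 2 percentage points (grey / blue / ochre / green / none)
* target present, with what was taken out counted in, in percent of the substrate first charged, after grey
* target present, with what was taken out counted in, in percent of the substrate first charged, after green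

**Share read.** The dawn run charges less coupling partner than substrate, at 0.561 equivalents, which makes partner the limiting reagent, and its target readings stand flat near 27.7 %. I assume one partner per coupled substrate and the dawn charge of partner used up, though partner was never read, so these readings give 0.493 target per partner; I carry this φ, the share of coupled material standing as target. It is read at 86 °C, and I take it over to 80 °C untested. In the spring flask substrate is the smaller charge, so φ puts target near 49.3 %, and the reading at 30.0 min is 47.7 %.

**Ochre bracket.** If the material that is not target is dead, taking target out gains nothing, and that is my floor. If it stays in exchange with target and restores φ, then removing a fraction x of target P gains xP(1−φ), or 22 percentage points, and that is my ceiling. Spring target drops 3.5 points in 7.00 min, then 1.3 points in 15.0 min; that fading, though scatter blurs it, looks like approach to a level, so I commit to ochre near the ceiling and to grey near the reading.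

**The forecast.** It gives 47.7 %, best none, grey 40 % and green 33 %, saying: “Removing target only preserves about 47 %, which is no gain over now”. That places ochre on my floor.

**The flask.**

    substrate + coupling partner → intermediate + released group (k = 1.80 /M/s, Ea = 47.0 kJ/mol)
    intermediate ⇌ target (K = 3.50, k = 0.00630 /s, Ea = 107 kJ/mol, ΔH = −33.0 kJ/mol)
    intermediate ⇌ isomer of the product (K = 2.60, k = 0.00290 /s, Ea = 115 kJ/mol, ΔH = −61.0 kJ/mol)
    substrate + target → side product (k = 0.00470 /M/s, Ea = 68.0 kJ/mol)
    2 substrate → self-condensation product (k = 0.0460 /M/s, Ea = 78.0 kJ/mol)
    (constants at 80 °C)

Target in the flask stands at 48.4 % at 30 min, and ochre gains 21 points, more than any other remedy and just under my ceiling; grey ends at 47.5 % and green at 49.1 %. In the scheme target, intermediate and isomer of the product interconvert, and at 30.0 min the flask holds target 48.4 %, isomer of the product 34.2 % and intermediate 13.6 %. The neighbour charged with 70 mM of substrate has 0.644 equiv of partner, with 0 % of that charge free at the end; φ on its partner charge reckons target at 31.8 %, and that flask holds target at 31.1 %.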